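**Retrosynthetic overview**

1. The target is a C2-symmetric bis-isoflavan: two (3R)-7-hydroxychroman units (ring A = benzo ring, ring C = pyran ring) sit on a symmetric diaryl ether made of two rings B. Both halves are built at the same time.
2. Last disconnection: both C3 stereocentres come from a twofold iridium-catalysed asymmetric hydrogenation of a bis(isoflav-3-ene) (C3=C4 in each ring C), followed by global debenzylation.
3. Key disconnection: each ring C is opened at O1–C2 by retro-oxa-6π electrocyclization to an ortho-quinone methide. This goes back by a retro-Petasis step (C3–C4) to a salicylaldehyde (ring A + C4) and a 1-arylvinyl trifluoroborate (ring B + C3 + C2).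
4. Enabling feature: O1 sits on ring A ortho to the ring carbon that carries C4. Ring A can therefore bind boron through O1 and then become the ortho-quinone methide O1=C8a–C4a=C4, which with C3=C2 is a 1-oxatriene that closes the O1–C2 bond.
5. Ring order: the two rings B are joined first (SNAr diaryl ether, twofold ortho-lithiation/oxidation, acetyl groups turned into vinylborates). Rings A are bought. Both rings C are closed together in the key step.

Key step: step 7

Assumption: the (4S,5S)-configured ThrePHOX iridium catalyst is taken, by analogy with known hydrogenations of 3-aryl-2H-chromenes, to give the (3R) centres; if the sense proves opposite, its (4R,5R) enantiomer is used.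

**Route**

Step 1
Reactants: 1 1-(4-fluoro-2-methoxyphenyl)ethanone; 2 1-(4-hydroxy-2-methoxyphenyl)ethanone
Product: 3 bis(4-acetyl-3-methoxyphenyl) ether
Conditions: K2CO3, DMAc, 130 °C
Reagents that add atoms: none
Why: Nucleophilic aromatic substitution (SNAr): the para-acetyl group activates the C–F carbon of 1 toward the phenoxide of 2, and the product is symmetric because both partners carry the same substitution pattern.

Step 2
Reactants: 3 bis(4-acetyl-3-methoxyphenyl) ether
Product: 4 bis[3-methoxy-4-(2-methyl-1,3-dioxolan-2-yl)phenyl] ether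
Conditions: ethylene glycol, TsOH·H2O (cat.), toluene, reflux, Dean–Stark
Reagents that add atoms: ethylene glycol, OCCO
Why: Acid-catalysed ketalization with azeotropic removal of water masks both aryl ketones so that an alkyllithium base can be used in the next step.

Step 3
Reactants: 4 bis[3-methoxy-4-(2-methyl-1,3-dioxolan-2-yl)phenyl] ether
Product: 8 bis(4-acetyl-2-hydroxy-3-methoxyphenyl) ether, via dilithiated bis-dioxolane 5 (not isolated), via bis(dimethoxyboryl) bis-dioxolane 6 (not isolated), via bis-phenol bis-dioxolane 7 (not isolated)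
Conditions: n-BuLi (2.5 equiv), TMEDA, THF, −20 to 0 °C; B(OMe)3, −78 °C to rt; AcOH then 30% H2O2, 0 °C to rt; then 1 M HCl, THF, rt
Reagents that add atoms: hydrogen peroxide, OO; water, O
Why: Directed ortho-metalation lithiates on each ring the only C–H flanked by two oxygen substituents (between the diaryl ether oxygen and the methoxy group); borylation and boronate oxidation convert C–Li into C–OH at that position, and aqueous acid then hydrolyses the dioxolanes.

Step 4
Reactants: 8 bis(4-acetyl-2-hydroxy-3-methoxyphenyl) ether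
Product: 9 bis[4-acetyl-2-(benzyloxy)-3-methoxyphenyl] ether
Conditions: BnBr, K2CO3, DMF, 50 °C
Reagents that add atoms: benzyl bromide, BrCc1ccccc1
Why: Williamson ether synthesis; under carbonate only the phenols are deprotonated, so the methyl ketones are not alkylated.

Step 5
Reactants: 9 bis[4-acetyl-2-(benzyloxy)-3-methoxyphenyl] ether
Product: 10 bis{2-(benzyloxy)-3-methoxy-4-[1-(trifluoromethanesulfonyloxy)vinyl]phenyl} ether
Conditions: KN(SiMe3)2, THF, −78 °C; then PhNTf2, −78 to 0 °C
Reagents that add atoms: N-phenyl-bis(trifluoromethanesulfonimide), O=S(=O)(N(c1ccccc1)S(=O)(=O)C(F)(F)F)C(F)(F)F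
Why: Enol triflate formation: each methyl ketone has only one enolizable side, and the potassium enolate is O-sulfonylated to the 1-arylvinyl triflate.

Step 6
Reactants: 10 bis{2-(benzyloxy)-3-methoxy-4-[1-(trifluoromethanesulfonyloxy)vinyl]phenyl} ether
Product: 12 dipotassium bis{2-(benzyloxy)-3-methoxy-4-[1-(trifluoroborato)vinyl]phenyl} ether, via bis(pinacol alkenylboronate) 11 (not isolated)
Conditions: B2pin2, PdCl2(PPh3)2 (3 mol %), PPh3, KOPh, toluene, 50 °C; then aq KHF2, MeOH, rt
Reagents that add atoms: bis(pinacolato)diboron, CC1(C)OB(OC1(C)C)B1OC(C)(C)C(C)(C)O1; potassium hydrogen difluoride, [K+].[F-].F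
Why: Miyaura borylation of the alkenyl triflates at zerovalent palladium, with the weak phenoxide base holding back Suzuki coupling of product with substrate; KHF2 then converts the crude pinacol esters into crystalline, bench-stable trifluoroborates.

Step 7
Reactants: 12 dipotassium bis{2-(benzyloxy)-3-methoxy-4-[1-(trifluoroborato)vinyl]phenyl} ether; 13 4-(benzyloxy)-2-hydroxybenzaldehyde (2.2 equiv)
Product: 16 bis{2-(benzyloxy)-4-[7-(benzyloxy)-2H-chromen-3-yl]-3-methoxyphenyl} ether, via bis(allylic dibenzylamine) Petasis adduct 14 (not isolated), via bis(ortho-quinone methide) 15 (not isolated)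
Conditions: Bn2NH (40 mol %), DMF, 80 °C
Reagents that add atoms: none
Why: Condensation of each aldehyde 13 with Bn2NH gives an iminium ion whose ortho-phenoxide displaces fluoride at boron, and the resulting ate complex transfers the 1-arylvinyl group intramolecularly to the iminium carbon (Petasis borono-Mannich reaction, forming C3–C4) to give 14. On heating, the ortho-hydroxybenzylic amine is expelled to give ortho-quinone methide 15, a 1-oxatriene O1=C8a–C4a=C4–C3=C2, and the amine re-enters the cycle. Each pyran ring then closes by thermal disrotatory oxa-6π electrocyclization, which forms the O1–C2 bond and restores the aromaticity of ring A; the closest known reaction type is the amine-catalysed Petasis/electrocyclization synthesis of 2H-chromenes from salicylaldehydes and alkenylboron reagents. No stereocentre is formed, since C3 and C4 stay sp2 and are reduced enantioselectively in step 8. The step needs alkenyl transfer to outrun protodeboronation and exclusive six-ring closure on both arms: the ortho-OH secures the first by delivering the alkenyl group within a boron chelate, and the second is inherent because only O1 and the terminal CH2 of the oxatriene can reach each other. In one operation both ring-A units are joined to the core and both pyran rings are closed, so four bonds and the full carbon skeleton arise from three simple components.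

Step 8
Reactants: 16 bis{2-(benzyloxy)-4-[7-(benzyloxy)-2H-chromen-3-yl]-3-methoxyphenyl} ether
Product: 17 bis{2-(benzyloxy)-4-[(3R)-7-(benzyloxy)chroman-3-yl]-3-methoxyphenyl} ether
Conditions: [Ir(cod)((4S,5S)-ThrePHOX)][B(3,5-(CF3)2C6H3)4] (4 mol %; ThrePHOX = O-[1-benzyl-1-(5-methyl-2-phenyl-4,5-dihydrooxazol-4-yl)-2-phenylethyl] diphenylphosphinite), H2 (50 bar), CH2Cl2, rt
Reagents that add atoms: none
Why: Iridium-catalysed asymmetric hydrogenation of a trisubstituted aryl-conjugated alkene with a cationic P,N-ligand catalyst, a reaction type established for 3-aryl-2H-chromenes; each C3 centre is set by catalyst-controlled facial delivery of H2, and because the two chromene units react independently the (R,R) product should be further enriched over the separable meso isomer.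

Step 9
Reactants: 17 bis{2-(benzyloxy)-4-[(3R)-7-(benzyloxy)chroman-3-yl]-3-methoxyphenyl} ether
Product: 18 bis{2-hydroxy-4-[(3R)-7-hydroxychroman-3-yl]-3-methoxyphenyl} ether (CNP0116832.1)
Conditions: H2 (1 atm), Pd/C (10 wt %), EtOAc/MeOH, rt
Reagents that add atoms: none
Why: Hydrogenolysis of the four benzyl aryl ethers; the chroman C–O bonds are not benzylic, the diaryl ether and methyl ethers are inert, and the C3 stereocentres are not touched.

**Compound list**

1 | 1-(4-fluoro-2-methoxyphenyl)ethanone | CC(=O)c1ccc(F)cc1OC | starting material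
2 | 1-(4-hydroxy-2-methoxyphenyl)ethanone | CC(=O)c1ccc(O)cc1OC | starting material
3 | bis(4-acetyl-3-methoxyphenyl) ether | CC(=O)c1ccc(Oc2ccc(C(C)=O)c(OC)c2)cc1OC | intermediate
4 | bis[3-methoxy-4-(2-methyl-1,3-dioxolan-2-yl)phenyl] ether | CC1(OCCO1)c2ccc(Oc3ccc(C4(C)OCCO4)c(OC)c3)cc2OC | intermediate
5 | bis[2-lithio-3-methoxy-4-(2-methyl-1,3-dioxolan-2-yl)phenyl] ether (formed in the flask) | CC1(OCCO1)c2ccc(Oc3ccc(C4(C)OCCO4)c(OC)c3[Li])c([Li])c2OC | intermediate
6 | bis[2-(dimethoxyboryl)-3-methoxy-4-(2-methyl-1,3-dioxolan-2-yl)phenyl] ether (formed in the flask) | CC1(OCCO1)c2ccc(Oc3ccc(C4(C)OCCO4)c(OC)c3B(OC)OC)c(B(OC)OC)c2OC | intermediate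
7 | bis[2-hydroxy-3-methoxy-4-(2-methyl-1,3-dioxolan-2-yl)phenyl] ether (formed in the flask) | CC1(OCCO1)c2ccc(Oc3ccc(C4(C)OCCO4)c(OC)c3O)c(O)c2OC | intermediate
8 | bis(4-acetyl-2-hydroxy-3-methoxyphenyl) ether | CC(=O)c1ccc(Oc2ccc(C(C)=O)c(OC)c2O)c(O)c1OC | intermediate
9 | bis[4-acetyl-2-(benzyloxy)-3-methoxyphenyl] ether | CC(=O)c1ccc(Oc2ccc(C(C)=O)c(OC)c2OCc3ccccc3)c(OCc4ccccc4)c1OC | intermediate
10 | bis{2-(benzyloxy)-3-methoxy-4-[1-(trifluoromethanesulfonyloxy)vinyl]phenyl} ether | C=C(OS(=O)(=O)C(F)(F)F)c1ccc(Oc2ccc(C(=C)OS(=O)(=O)C(F)(F)F)c(OC)c2OCc3ccccc3)c(OCc4ccccc4)c1OC | intermediate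
11 | bis{2-(benzyloxy)-3-methoxy-4-[1-(4,4,5,5-tetramethyl-1,3,2-dioxaborolan-2-yl)vinyl]phenyl} ether (formed in the flask) | C=C(B1OC(C)(C)C(C)(C)O1)c2ccc(Oc3ccc(C(=C)B4OC(C)(C)C(C)(C)O4)c(OC)c3OCc5ccccc5)c(OCc6ccccc6)c2OC | intermediate
12 | dipotassium bis{2-(benzyloxy)-3-methoxy-4-[1-(trifluoroborato)vinyl]phenyl} ether | [K+].[K+].C=C([B-](F)(F)F)c1ccc(Oc2ccc(C(=C)[B-](F)(F)F)c(OC)c2OCc3ccccc3)c(OCc4ccccc4)c1OC | intermediate
13 | 4-(benzyloxy)-2-hydroxybenzaldehyde | O=Cc1ccc(OCc2ccccc2)cc1O | starting material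
14 | bis{2-(benzyloxy)-4-[3-(4-(benzyloxy)-2-hydroxyphenyl)-3-(dibenzylamino)prop-1-en-2-yl]-3-methoxyphenyl} ether, stereoisomer mixture at the amine-bearing carbons (formed in the flask) | C=C(C(N(Cc1ccccc1)Cc1ccccc1)c1ccc(OCc2ccccc2)cc1O)c1ccc(Oc2ccc(C(=C)C(N(Cc3ccccc3)Cc3ccccc3)c3ccc(OCc4ccccc4)cc3O)c(OC)c2OCc2ccccc2)c(OCc2ccccc2)c1OC | intermediate
15 | bis(ortho-quinone methide): each ring B carries a buta-1,3-dien-2-yl unit whose C4 is the exocyclic methide carbon of a 3-(benzyloxy)-6-methylenecyclohexa-2,4-dienone (formed in the flask) | C=C(C=C1C=CC(OCc2ccccc2)=CC1=O)c1ccc(Oc2ccc(C(=C)C=C3C=CC(OCc4ccccc4)=CC3=O)c(OC)c2OCc2ccccc2)c(OCc2ccccc2)c1OC | intermediate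
16 | bis{2-(benzyloxy)-4-[7-(benzyloxy)-2H-chromen-3-yl]-3-methoxyphenyl} ether | COc1c(C2=Cc3ccc(OCc4ccccc4)cc3OC2)ccc(Oc2ccc(C3=Cc4ccc(OCc5ccccc5)cc4OC3)c(OC)c2OCc2ccccc2)c1OCc1ccccc1 | intermediate
17 | bis{2-(benzyloxy)-4-[(3R)-7-(benzyloxy)chroman-3-yl]-3-methoxyphenyl} ether | COc1c([C@@H]2COc3cc(OCc4ccccc4)ccc3C2)ccc(Oc2ccc([C@@H]3COc4cc(OCc5ccccc5)ccc4C3)c(OC)c2OCc2ccccc2)c1OCc1ccccc1 | intermediate
18 | bis{2-hydroxy-4-[(3R)-7-hydroxychroman-3-yl]-3-methoxyphenyl} ether | COc1c([C@@H]2COc3cc(O)ccc3C2)ccc(Oc2ccc([C@@H]3COc4cc(O)ccc4C3)c(OC)c2O)c1O | target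

**Step count and risks**

Total steps: 9. Longest linear sequence: 9 steps (from 1 or 2 to 18); aldehyde 13 enters in step 7.

Steps most likely to fail:

Step 7. The alkenyl transfer from the hindered, ortho-substituted 1-arylvinyl borate may be slow, so that protodeboronation or reaction on only one arm competes. The fallback sets out from 10 and comes back at 16; it makes the C3–C4 bonds by carbonyl addition of an alkenylchromium reagent. Aldehyde 13 is first protected with MOMCl and iPr2NEt in CH2Cl2 as 4-(benzyloxy)-2-(methoxymethoxy)benzaldehyde F1. Nozaki–Hiyama–Kishi coupling of bis(enol triflate) 10 with F1 (CrCl2, NiCl2 cat., DMF, rt) should give the bis(allylic alcohol) bis{2-(benzyloxy)-4-[3-(4-(benzyloxy)-2-(methoxymethoxy)phenyl)-3-hydroxyprop-1-en-2-yl]-3-methoxyphenyl} ether F2 as a mixture of carbinol stereoisomers. Catalytic TsOH in MeOH/THF then removes both methoxymethyl groups and dehydrates the ortho-hydroxybenzylic allylic alcohols to the same bis(ortho-quinone methide) 15, which electrocyclizes to 16.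

Step 8. Facial selectivity may be insufficient on one or both chromene units, whose aryl group carries an ortho-methoxy substituent; in a twofold reduction this shows up as meso and enantiomeric contamination. The fallback sets out from 16 and comes back at 18; it replaces asymmetric catalysis by resolution. Hydrogenation over Pd/C (H2, EtOAc/MeOH) saturates both chromene double bonds without facial control and cleaves the four benzyl ethers, giving the stereoisomer mixture bis[2-hydroxy-4-(7-hydroxychroman-3-yl)-3-methoxyphenyl] ether F3 (racemate plus meso form). The meso isomer is removed by chromatography or crystallization, and the racemate is resolved by preparative HPLC on a chiral stationary phase to give 18.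

Step 3. The second lithiation may be incomplete, or metalation may occur ortho to a dioxolane instead of between the two oxygen substituents. The fallback sets out from 1 and comes back at 9; it installs the oxygen on the monomer, where the site between fluorine and methoxy is unambiguous. Compound 1 is ketalized (ethylene glycol, TsOH, toluene, Dean–Stark) to 2-(4-fluoro-2-methoxyphenyl)-2-methyl-1,3-dioxolane F4. n-BuLi in THF at −78 °C, kept cold to avoid aryne formation, gives 2-(4-fluoro-3-lithio-2-methoxyphenyl)-2-methyl-1,3-dioxolane F5; B(OMe)3 gives the dimethyl boronate 2-[3-(dimethoxyboryl)-4-fluoro-2-methoxyphenyl]-2-methyl-1,3-dioxolane F6; AcOH/H2O2 gives 6-fluoro-2-methoxy-3-(2-methyl-1,3-dioxolan-2-yl)phenol F7; and aqueous HCl gives 1-(4-fluoro-3-hydroxy-2-methoxyphenyl)ethanone F8. Benzylation (BnBr, K2CO3, DMF) gives 1-[3-(benzyloxy)-4-fluoro-2-methoxyphenyl]ethanone F9. Half of F9 is hydrolysed with KOH in DMSO/H2O to 1-[3-(benzyloxy)-4-hydroxy-2-methoxyphenyl]ethanone F10. SNAr of F10 with the remaining F9 (K2CO3, DMAc, 130 °C) gives 9.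

**Further compounds**

F1 | step 7 | 4-(benzyloxy)-2-(methoxymethoxy)benzaldehyde | COCOc1cc(OCc2ccccc2)ccc1C=O
F2 | step 7 | bis{2-(benzyloxy)-4-[3-(4-(benzyloxy)-2-(methoxymethoxy)phenyl)-3-hydroxyprop-1-en-2-yl]-3-methoxyphenyl} ether (carbinol stereoisomer mixture) | C=C(C(O)c1ccc(OCc2ccccc2)cc1OCOC)c1ccc(Oc2ccc(C(=C)C(O)c3ccc(OCc4ccccc4)cc3OCOC)c(OC)c2OCc2ccccc2)c(OCc2ccccc2)c1OC
F3 | step 8 | bis[2-hydroxy-4-(7-hydroxychroman-3-yl)-3-methoxyphenyl] ether (racemate plus meso form) | COc1c(C2COc3cc(O)ccc3C2)ccc(Oc2ccc(C3COc4cc(O)ccc4C3)c(OC)c2O)c1O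
F4 | step 3 | 2-(4-fluoro-2-methoxyphenyl)-2-methyl-1,3-dioxolane | CC1(OCCO1)c2ccc(F)cc2OC
F5 | step 3 | 2-(4-fluoro-3-lithio-2-methoxyphenyl)-2-methyl-1,3-dioxolane | CC1(OCCO1)c2ccc(F)c([Li])c2OC
F6 | step 3 | 2-[3-(dimethoxyboryl)-4-fluoro-2-methoxyphenyl]-2-methyl-1,3-dioxolane | CC1(OCCO1)c2ccc(F)c(B(OC)OC)c2OC
F7 | step 3 | 6-fluoro-2-methoxy-3-(2-methyl-1,3-dioxolan-2-yl)phenol | CC1(OCCO1)c2ccc(F)c(O)c2OC
F8 | step 3 | 1-(4-fluoro-3-hydroxy-2-methoxyphenyl)ethanone | CC(=O)c1ccc(F)c(O)c1OC
F9 | step 3 | 1-[3-(benzyloxy)-4-fluoro-2-methoxyphenyl]ethanone | CC(=O)c1ccc(F)c(OCc2ccccc2)c1OC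
F10 | step 3 | 1-[3-(benzyloxy)-4-hydroxy-2-methoxyphenyl]ethanone | CC(=O)c1ccc(O)c(OCc2ccccc2)c1OC
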